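The theta run with 5 mM of substrate and the alpha run with 7.5 mM showed me no clear shift in isomer of the product A or target with the charge, so I used a bench rule for the new flask: read the ratio of the two at a given time from the earlier runs and carry it over unchanged.

| flask | substrate | remark | time |
|---|---|---|---|
| theta | 5 mM | run made earlier |  |
| alpha | 7.5 mM | run made earlier |  |
| flask | 10 mM |  | 6.0 min |

| run | time / min | isomer of the product A / % | target / % |
|---|---|---|---|
| theta | 0.417 | 13.9 | 5.0 |
| theta | 0.667 | 17.4 | 5.0 |
| theta | 1.33 | 21.1 | 3.9 |
| theta | 2.50 | 23.9 | 3.5 |
| theta | 5.00 | 28.6 | 2.1 |
| alpha | 0.417 | 12.5 | 5.1 |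
| alpha | 0.667 | 18.0 | 1.9 |
| alpha | 1.33 | 20.2 | 1.6 |
| alpha | 2.50 | 20.2 | 4.0 |
| alpha | 5.00 | 25.6 | 3.5 |

(standard deviation of a reading: 1 percentage point)



- ratio of isomer of the product A to target at 8.0 s
- ratio of isomer of the product A to target at 50 s
- ratio of isomer of the product A to target at 6.0 min
- which of isomer of the product A and target there is more of at 6.0 min

Single ratios were poor, because at the last reading the theta run gave 13.6 and the alpha run 7.31, with target at 2.1% and 3.5% against a scatter of 1 percentage point. So I pooled the runs. The late odds, the sum of the two last isomer readings over the sum of the two last target readings, a ratio of amounts read at 5.00 min, came to 9.68. The target sum carried a scatter of about a quarter of itself, and the odds carry the same.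

The flask's last time is 1.20 times the last reading, so I took the late odds as my figure for 6.0 min. The rule stopped at the early end, since 8.0 s is about a third of the first reading time. The same pooling gave 2.61 at that first reading, and the ratio was rising from there, so I could say only that the ratio at 8.0 s lay lower.

The forecast gave 2 at 8.0 s, 5 at 50 s and 10 at 6.0 min, a little above my late odds, with isomer of the product A ahead. It rested on the words “no clear concentration effect”.

The flask gave 1.16, 4.90 and 8.30 at those times, with isomer of the product A ahead, 22.7% against 2.73%.

    substrate → intermediate (k = 0.0480 /s)
    intermediate ⇌ target (K = 4.00, k = 0.0960 /s)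
    intermediate ⇌ isomer of the product A (K = 150, k = 0.0400 /s)
    2 substrate → homo dimer (k = 4.50 /M/s)
    target ⇌ isomer of the product B (K = 11.0, k = 0.460 /s)

Target and isomer of the product B relaxed into each other with a half-life of 1.38 s, far shorter than 6.0 min. Isomer of the product A went back through intermediate with a half-life of 43 min, far longer than 6.0 min. At 6.0 min the flask held 30.4% of isomer of the product B beside 2.73% of target, and its ratio stood 14.3% below my late odds. The neighbour flask with 25 mM of substrate held less isomer of the product A, 15.0%, and less target, 1.80%, yet its ratio at 6.0 min was 8.32.

(All runs are simulated with constants of no real substance, noise included.)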